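## Analysis of the target

- The target is a (3R)-isoflavan. Ring A is a fully substituted phloroglucinol-type benzene carrying 5-OMe, 6-prenyl and 7-OH, with H only at C8. Ring C is the dihydropyran O1–C2–C3–C4–C4a–C8a. Ring B is attached at C3 and carries 4'-OH. Ring D is a 2,2-dimethyl-2H-pyran fused to ring B through O2' and C3'.
- C3 is the only stereocentre. It sits between two methylene groups (C2 and C4) and has no neighbouring heteroatom, so it must be created by a C–C bond formation or a protonation under external control.
- Sensitive groups: the prenyl alkene next to the 7-OH closes to a chroman in acid. The chromene alkene of ring D is activated by two ortho oxygens and is hydrated or dimerised by strong acid. Both alkenes rule out hydrogenation and hydrogenolysis, and with them benzyl ethers and asymmetric hydrogenation of an isoflavene.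
- The two free phenols on electron-rich rings are easily oxidised as phenoxides.
- The difficulties are three: telling apart the three oxygens of ring A and placing the prenyl group exactly between O5 and O7; fusing ring D in the angular sense (pyran oxygen next to C1'); and setting a lone benzylic stereocentre.
- The strategy rests on two facts. C4 is ortho to O1 on the electron-rich ring A, so O1–C8a–C4a–C4 is a masked ortho-quinone methide. C3 is the α-carbon of an arylacetic acid built on ring B, and the carboxyl carbon of that acid is C2.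

## Retrosynthetic reasoning

**25 ⇐ 24.** Only the two O–Si bonds are cut. Both phenols are carried as triisopropylsilyl ethers because fluoride is the one deprotection mode that leaves the prenyl group, the chromene alkene and the C3 centre alone. The forward step has to free two phenols without acid or reduction.

**24 ⇐ 23.** The O1–C2 bond of ring C is cut. It is an aryl alkyl ether at a primary carbon, so it can be closed by intramolecular Mitsunobu etherification, in which C3 is a bystander. Cutting C8a–O1 instead would call for an aryl C–O coupling on a hindered, electron-rich ring. The gain is an open phenol-alcohol, 23, whose C4–C3–C2 chain is a 2-aryl-3-arylpropan-1-ol.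

**23 ⇐ 22.** C2 is raised to the carboxyl oxidation level and tied to O1 as a lactone. The dihydrocoumarin 22 is the natural product of joining an acyl enolate to an ortho-quinone methide. The forward step is a hydride reduction that must be faster than enolisation at C3.

**22 ⇐ 11 + 19 (through 20 and 21).** C3–C4 and the acyl C2–O1 bond are cut together. This is the place to cut because each fragment then holds one complete aromatic half of the molecule, and the union forms ring C and the stereocentre in one catalytic operation. Sulfone 11 releases the ortho-quinone methide 21 under base. Acid 19, activated as the mixed anhydride 20, supplies a catalyst-bound enolate. Cutting C3–C1' would require an asymmetric α-arylation with a hindered chromenyl partner, and cutting C4–C4a would require a Friedel–Crafts alkylation that cannot distinguish C4a from C8. The forward reaction must control the enolate face and must not racemise the acidic α-aryl lactone.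

**11 ⇐ 9 (through 10), 9 ⇐ 8 ⇐ 7.** The C4–S bond is cut back to a benzylic alcohol and then to the formyl group of a salicylaldehyde. The benzylic carbon is thus in place from the first step and never has to be introduced regioselectively. The MOM ether on the oxygen that becomes O1 keeps it distinct from the oxygen that becomes the 5-methoxy group. It is removed at the aldehyde stage, where the ortho carbonyl makes it labile.

**7 ⇐ 6 ⇐ 3 + 5; 3 ⇐ 2 ⇐ 1; 5 ⇐ 4.** The C6–prenyl bond is cut by an aromatic Claisen transposition. The allyl group is first hung on the oxygen that later carries the methyl group. That oxygen has only one free ortho carbon, and this carbon lies between O5 and O7. Direct C-prenylation of 1 could not tell the two ring positions or the two ortho oxygens apart. The forward sequence needs three selective O-functionalisations of 1, each ruled by the hydrogen bond to the formyl group.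

**19 ⇐ 18 ⇐ 17 ⇐ 16.** The carboxyl carbon, the future C2, is removed, leaving an aryl aldehyde. The forward route is a one-carbon homologation through an enol ether and the arylacetaldehyde. It avoids cyanide chemistry and strong base, which the aryl silyl ether would not survive.

**16 ⇐ 15 ⇐ 13 + 14; 13 ⇐ 12.** Ring D is cut at O–CMe2 and at C3'–C4'' by a retro propargyl Claisen cascade. With O4 of 12 silylated, the propargyl ether can only sit on O2. Its single free ortho carbon lies between the two oxygens, so the pyran fuses in the angular sense and the formyl carbon ends at chromene C8, which is C1' of the target.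

## Alternatives that were turned down

**Alternative 1: ring A by benzannulation of a cyclobutenone with an alkynyl ether.**
- Disconnection: ring A is cut at C6–C7, C4a–C5 and C7–C8. The pieces are a 3-silyloxycyclobutenone A2, which carries C8, C8a, C4a and the whole C4–C3–C2 chain with ring B, and the methoxyalkyne A3, which carries C5 and C6 with the methoxy and prenyl groups.
- Forward key step: heating opens A2 to a vinylketene, which adds A3 by [2+2]. A 4π opening and a 6π closure then give the phenol A1.
- For: the positions of all six ring A substituents follow from the connectivity of the pericyclic cascade, with no selective protection of a phloroglucinol. On this point it is stronger than the chosen route, which spends a MOM group and relies on three selective O-functionalisations. Its C3 centre has no neighbouring carbonyl group and cannot epimerise.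
- Against:
  - The key step creates no stereocentre, so C3 must be set earlier by a separate asymmetric step on the way to A2.
  - A2 needs a long linear sequence (chiral acid, ketene, [2+2], silylation), and A3 is a sensitive ynol ether with its own synthesis.
  - A1 emerges with the 7-OH free and the oxygen at C8a silylated, the reverse of what ring closure needs, so protecting groups must be reshuffled before O1–C2 can be formed.
  - The annulation builds from acyclic parts a benzene ring that an inexpensive phloroglucinol aldehyde already contains.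
- Comparison: the chosen strategy is more convergent and makes the stereocentre at the point of fragment union.

**Alternative 2: ring B by photochemical Wolff benzannulation on a preformed chroman.**
- Disconnection: ring B is cut at C2'–C3', C4'–C5' and C1'–C2'. The pieces are the diazo enone A5, which carries the finished rings A and C, and the silyloxyalkyne A6.
- Forward key step: irradiation of A5 gives a vinylketene by Wolff rearrangement. A [2+2] addition to A6, 4π opening and 6π closure then give the phenol A4.
- For: the two ring B oxygens come out differentiated (2'-OH free, O4' silylated), which is what ring D construction needs. The chosen route has to earn this by selective silylation of 12, so the alternative is stronger here. The C3 centre sits in a saturated chroman and is configurationally safe after the key step.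
- Against:
  - Ring D must still be added afterwards on the full molecule.
  - Ring A must be made by much the same steps as in the chosen route.
  - C3 must be set before the key step, in a chroman-3-yl carbonyl precursor of A5. That centre is α to a carbonyl and β to an aryloxy group, so it can epimerise and lose phenoxide by elimination, a worse liability than the acidic C3–H of 22.
  - The diazo ketone and the ultraviolet irradiation add handling and absorption problems with the aryl ether chromophores.
- Comparison: the sequence is linear and clearly longer, and it builds a plain resorcinol ring by elaborate means.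

**Alternative 3: ring A by Dieckmann closure onto a dihydropyran.**
- Disconnection: the C5–C6 bond of ring A is cut. The precursor is a keto ester such as A8, in which ring C is a dihydropyran bearing the C5 ester on C4a and a prenylated β-keto chain on C8a.
- Forward key step: two equivalents of a lithium amide base form a dianion. Its C6 enolate attacks the ester, and the cyclic 1,3-dione enolises to the aromatic diol A7.
- For: ring C exists before ring A, so neither lactone reduction nor Mitsunobu closure is needed, and there is no acidic C3–H at any stage. The prenyl position is fixed by the chain. On these points it is as good as or better than the chosen route.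
- Against:
  - A7 has free hydroxyls at both C5 and C7. The target needs the methyl on the more hindered O5, whereas alkylation prefers O7, so extra protection steps of doubtful selectivity follow.
  - Both hydroxyls flank the prenyl group, so chroman formation is a risk.
  - A8 is a chiral β-alkoxyacrylate whose synthesis, including its own asymmetric step, is long.
  - The site of the second deprotonation (C6 against C8) and C- against O-acylation are uncertain.
- Comparison: the chosen strategy differentiates O5 and O7 from the first steps and uses a catalytic asymmetric union.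

Key step: step 15

Assumption: the usual facial model for isothiourea-bound enolates is taken to hold for an unsubstituted methide, which assigns (2S,3R)-HyperBTM to the (R) product; if the first run shows the opposite sense, the (2R,3S) catalyst is used instead.

## Route

**Step 1**
Reactants: 1 2,4,6-trihydroxybenzaldehyde
Product: 2 2,6-dihydroxy-4-[(triisopropylsilyl)oxy]benzaldehyde
Conditions: i-Pr3SiCl (1.05 equiv), imidazole, DMF, 0 °C
Reagents that add atoms: triisopropylsilyl chloride, CC(C)[Si](Cl)(C(C)C)C(C)C
Why: Phenol silylation; the 4-hydroxyl is the least hindered and the only one not engaged in a hydrogen bond to the formyl group, so one equivalent of the bulky chloride should react there.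

**Step 2**
Reactants: 2 2,6-dihydroxy-4-[(triisopropylsilyl)oxy]benzaldehyde
Product: 3 2-hydroxy-6-(methoxymethoxy)-4-[(triisopropylsilyl)oxy]benzaldehyde
Conditions: MeOCH2Cl (1.2 equiv), i-Pr2NEt, CH2Cl2, 0 °C to rt
Reagents that add atoms: chloromethyl methyl ether, COCCl
Why: O-alkylation to the MOM acetal; the two ortho hydroxyls are equivalent, and once one is capped the other is locked in a chelate with the aldehyde, so the reaction should stop at the mono-ether.

**Step 3**
Reactants: 4 2-methylbut-3-en-2-ol
Product: 5 tert-butyl 2-methylbut-3-en-2-yl carbonate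
Conditions: n-BuLi, THF, −78 °C; then Boc2O, −78 °C to rt
Reagents that add atoms: di-tert-butyl dicarbonate, CC(C)(C)OC(=O)OC(=O)OC(C)(C)C
Why: Acylation of the tertiary lithium alkoxide gives the mixed carbonate, the ionisable partner for the allylic etherification.

**Step 4**
Reactants: 3 2-hydroxy-6-(methoxymethoxy)-4-[(triisopropylsilyl)oxy]benzaldehyde; 5 tert-butyl 2-methylbut-3-en-2-yl carbonate
Product: 6 2-(methoxymethoxy)-6-[(2-methylbut-3-en-2-yl)oxy]-4-[(triisopropylsilyl)oxy]benzaldehyde
Conditions: Pd(PPh3)4 (3 mol%), THF, 0 °C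
Reagents that add atoms: none
Why: Tsuji–Trost O-allylation: the palladium catalyst ionises 5 with loss of CO2 and the tert-butoxide set free deprotonates the chelated phenol. At low temperature phenoxides attack the 1,1-dimethylallyl palladium cation at its substituted end, so the tertiary ether should form under kinetic control.

**Step 5**
Reactants: 6 2-(methoxymethoxy)-6-[(2-methylbut-3-en-2-yl)oxy]-4-[(triisopropylsilyl)oxy]benzaldehyde
Product: 7 2-hydroxy-6-(methoxymethoxy)-3-(3-methylbut-2-en-1-yl)-4-[(triisopropylsilyl)oxy]benzaldehyde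
Conditions: PhMe, 110 °C
Reagents that add atoms: none
Why: Aromatic Claisen rearrangement ([3,3]): the allyl unit moves, with its ends exchanged, to the only free ortho carbon of that oxygen, which lies between the two oxygens. Enolisation restores the chelated phenol, so the prenyl group ends next to the oxygen that is methylated in step 6.

**Step 6**
Reactants: 7 2-hydroxy-6-(methoxymethoxy)-3-(3-methylbut-2-en-1-yl)-4-[(triisopropylsilyl)oxy]benzaldehyde
Product: 8 2-methoxy-6-(methoxymethoxy)-3-(3-methylbut-2-en-1-yl)-4-[(triisopropylsilyl)oxy]benzaldehyde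
Conditions: MeI, K2CO3, acetone, 50 °C
Reagents that add atoms: iodomethane, CI
Why: Williamson methylation of the only free hydroxyl; dry carbonate in acetone is mild enough for the aryl silyl ether.

**Step 7**
Reactants: 8 2-methoxy-6-(methoxymethoxy)-3-(3-methylbut-2-en-1-yl)-4-[(triisopropylsilyl)oxy]benzaldehyde
Product: 9 6-hydroxy-2-methoxy-3-(3-methylbut-2-en-1-yl)-4-[(triisopropylsilyl)oxy]benzaldehyde
Conditions: 3 M aq HCl, THF, 45 °C
Reagents that add atoms: none
Why: Acid hydrolysis of an aryl MOM acetal that is activated by the ortho formyl group. The prenyl group has only ether neighbours and cannot close to a chroman, and a silyl ether para to a formyl group is slow to hydrolyse in acid.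

**Step 8**
Reactants: 9 6-hydroxy-2-methoxy-3-(3-methylbut-2-en-1-yl)-4-[(triisopropylsilyl)oxy]benzaldehyde
Product: 11 3-methoxy-4-(3-methylbut-2-en-1-yl)-2-[(4-methylbenzenesulfonyl)methyl]-5-[(triisopropylsilyl)oxy]phenol, via salicyl alcohol 10 (not isolated)
Conditions: NaBH4, THF/EtOH, 0 °C; then TolSO2Na (3 equiv), HCO2H, H2O, 0 °C to rt
Reagents that add atoms: sodium 4-methylbenzenesulfinate, Cc1ccc(cc1)S(=O)[O-].[Na+]
Why: Borohydride reduction gives the salicyl alcohol 10, which ionises in dilute formic acid to a benzylic cation stabilised by three oxygen donors. The sulfinate traps it at sulfur (S-alkylation of a sulfinate) to give the benzylic sulfone, a bench-stable store of the quinone methide.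

**Step 9**
Reactants: 12 2,4-dihydroxybenzaldehyde
Product: 13 2-hydroxy-4-[(triisopropylsilyl)oxy]benzaldehyde
Conditions: i-Pr3SiCl (1.05 equiv), imidazole, CH2Cl2, 0 °C
Reagents that add atoms: triisopropylsilyl chloride, CC(C)[Si](Cl)(C(C)C)C(C)C
Why: Selective phenol silylation; the 2-hydroxyl is chelated to the formyl group and hindered, so the 4-hydroxyl should react.

**Step 10**
Reactants: 13 2-hydroxy-4-[(triisopropylsilyl)oxy]benzaldehyde; 14 3-chloro-3-methylbut-1-yne
Product: 15 2-[(2-methylbut-3-yn-2-yl)oxy]-4-[(triisopropylsilyl)oxy]benzaldehyde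
Conditions: DBU, CuCl2 (1 mol%), MeCN, 0 °C
Reagents that add atoms: none
Why: Copper-catalysed propargylic etherification (copper acetylide/allenylidene pathway) of the phenol with the tertiary chloride; O4 is blocked, so the ether can only form on O2, and dry conditions at 0 °C should spare the silyl ether.

**Step 11**
Reactants: 15 2-[(2-methylbut-3-yn-2-yl)oxy]-4-[(triisopropylsilyl)oxy]benzaldehyde
Product: 16 2,2-dimethyl-5-[(triisopropylsilyl)oxy]-2H-chromene-8-carbaldehyde
Conditions: o-xylene, 140 °C
Reagents that add atoms: none
Why: Propargyl Claisen cascade: [3,3] shift to the free ortho carbon, enolisation, 1,5-hydrogen shift and 6π oxa-electrocyclisation give the 2,2-dimethyl-2H-chromene. The other ortho carbon bears the formyl group, so the pyran can only fuse in the angular sense, with its oxygen next to the formyl carbon.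

**Step 12**
Reactants: 16 2,2-dimethyl-5-[(triisopropylsilyl)oxy]-2H-chromene-8-carbaldehyde
Product: 17 8-(2-methoxyethenyl)-2,2-dimethyl-5-[(triisopropylsilyl)oxy]-2H-chromene (E/Z mixture)
Conditions: Ph3P(CH2OMe)Cl, NaN(SiMe3)2, THF, 0 °C; then 16, 0 °C to rt
Reagents that add atoms: (methoxymethyl)triphenylphosphonium chloride, COC[P+](c1ccccc1)(c1ccccc1)c1ccccc1.[Cl-]
Why: Wittig reaction with the methoxymethylene ylide turns the aldehyde into the enol ether of the homologous aldehyde; the alkene geometry is of no consequence.

**Step 13**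
Reactants: 17 8-(2-methoxyethenyl)-2,2-dimethyl-5-[(triisopropylsilyl)oxy]-2H-chromene (E/Z mixture)
Product: 18 2-{2,2-dimethyl-5-[(triisopropylsilyl)oxy]-2H-chromen-8-yl}acetaldehyde
Conditions: 2 M aq HCl, THF, 40 °C
Reagents that add atoms: water, O
Why: Enol ether hydrolysis: protonation at the benzylic carbon, addition of water and loss of methanol give the arylacetaldehyde, which is taken on at once because it enolises easily.

**Step 14**
Reactants: 18 2-{2,2-dimethyl-5-[(triisopropylsilyl)oxy]-2H-chromen-8-yl}acetaldehyde
Product: 19 2-{2,2-dimethyl-5-[(triisopropylsilyl)oxy]-2H-chromen-8-yl}acetic acid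
Conditions: NaClO2, NaH2PO4, 2-methylbut-2-ene, t-BuOH/H2O, 0 °C to rt
Reagents that add atoms: sodium chlorite, [Na+].[O-]Cl=O
Why: Pinnick oxidation; chlorous acid oxidises the aldehyde only, and the excess alkene scavenger removes hypochlorous acid before it can attack the chromene or the electron-rich ring.

**Step 15**
Reactants: 19 2-{2,2-dimethyl-5-[(triisopropylsilyl)oxy]-2H-chromen-8-yl}acetic acid; 11 3-methoxy-4-(3-methylbut-2-en-1-yl)-2-[(4-methylbenzenesulfonyl)methyl]-5-[(triisopropylsilyl)oxy]phenol
Product: 22 (3R)-3-{2,2-dimethyl-5-[(triisopropylsilyl)oxy]-2H-chromen-8-yl}-5-methoxy-6-(3-methylbut-2-en-1-yl)-7-[(triisopropylsilyl)oxy]-3,4-dihydro-2H-chromen-2-one, via pivalic mixed anhydride 20 (not isolated), via ortho-quinone methide 21 (not isolated)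
Conditions: 19 (1.5 equiv), t-BuCOCl, i-Pr2NEt, CH2Cl2, 0 °C; then (2S,3R)-HyperBTM [(2S,3R)-3-isopropyl-2-phenyl-3,4-dihydro-2H-benzo[4,5]thiazolo[3,2-a]pyrimidine] (10 mol%), 11, Cs2CO3 (in portions), 0 °C
Reagents that add atoms: pivaloyl chloride, CC(C)(C)C(=O)Cl (its atoms are found in 20 only, none in 21 or 22)
Why: The acid is first converted into the mixed anhydride 20, which acylates the isothiourea at nitrogen; deprotonation of the acyl ammonium ion gives a (Z)-ammonium enolate held flat by an O···S contact. Carbonate deprotonates the phenol of 11 and the phenoxide expels sulfinate, helped by the 5-methoxy and 7-silyloxy donors, to give the ortho-quinone methide 21, which is strongly electrophilic at its exocyclic carbon, the future C4. Conjugate addition of the enolate carbon to that carbon forms C3–C4 and restores the aromaticity of ring A, and the phenoxide so formed attacks the acyl ammonium carbonyl (6-exo-trig acyl substitution), which forms O1–C2, closes ring C as the lactone and frees the catalyst. The closest known reaction type is the isothiourea- or carbene-catalysed Michael addition–lactonisation (formal [4+2]) of acyl enolate equivalents with ortho-quinone methides made in situ, which gives 3-substituted dihydrocoumarins. C3 is the only new stereocentre because the methide carbon carries two hydrogens; it is set by the catalyst, whose C2 phenyl group covers one face of the enolate, so that the methide should add to the open Re face, which corresponds to (R). The step needs C-alkylation of the enolate to outrun self-condensation of 21 and O-acylation of the phenol of 11; the excess of 19, the portionwise addition of base and the fast loss of sulfinate from the electron-rich phenoxide serve this. The α-aryl lactone is acidic at C3, so a heterogeneous carbonate, low temperature and immediate reduction in step 16 are used to protect the configuration.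

**Step 16**
Reactants: 22 (3R)-3-{2,2-dimethyl-5-[(triisopropylsilyl)oxy]-2H-chromen-8-yl}-5-methoxy-6-(3-methylbut-2-en-1-yl)-7-[(triisopropylsilyl)oxy]-3,4-dihydro-2H-chromen-2-one
Product: 23 2-[(2R)-2-{2,2-dimethyl-5-[(triisopropylsilyl)oxy]-2H-chromen-8-yl}-3-hydroxypropyl]-3-methoxy-4-(3-methylbut-2-en-1-yl)-5-[(triisopropylsilyl)oxy]phenol
Conditions: LiBH4, THF, 0 °C
Reagents that add atoms: none
Why: Hydride reduction of an aryl ester (lactone) to the primary alcohol and the phenol. LiBH4 is a weak base and spares aryl silyl ethers and alkenes, and no bond to C3 is made or broken, so the configuration should be retained.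

**Step 17**
Reactants: 23 2-[(2R)-2-{2,2-dimethyl-5-[(triisopropylsilyl)oxy]-2H-chromen-8-yl}-3-hydroxypropyl]-3-methoxy-4-(3-methylbut-2-en-1-yl)-5-[(triisopropylsilyl)oxy]phenol
Product: 24 (3R)-3-{2,2-dimethyl-5-[(triisopropylsilyl)oxy]-2H-chromen-8-yl}-5-methoxy-6-(3-methylbut-2-en-1-yl)-7-[(triisopropylsilyl)oxy]chromane
Conditions: PPh3, DIAD, THF, 0 °C to rt
Reagents that add atoms: none
Why: Intramolecular Mitsunobu etherification: the only free phenol displaces the activated primary alcohol (6-exo-tet) and forms O1–C2. C3 is not a reacting centre, so its configuration is kept.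

**Step 18**
Reactants: 24 (3R)-3-{2,2-dimethyl-5-[(triisopropylsilyl)oxy]-2H-chromen-8-yl}-5-methoxy-6-(3-methylbut-2-en-1-yl)-7-[(triisopropylsilyl)oxy]chromane
Product: 25 (3R)-3-(5-hydroxy-2,2-dimethyl-2H-chromen-8-yl)-5-methoxy-6-(3-methylbut-2-en-1-yl)chroman-7-ol
Conditions: Bu4NF (2.5 equiv), AcOH, THF, 0 °C
Reagents that add atoms: none
Why: Fluoride cleavage of both aryl silyl ethers; acetic acid buffers the phenoxides against oxidation, and the prenyl and chromene alkenes, which would not survive acidic or reductive deprotection, stay intact.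

## Compound list

1 | 2,4,6-trihydroxybenzaldehyde | O=Cc1c(O)cc(O)cc1O | starting material
2 | 2,6-dihydroxy-4-[(triisopropylsilyl)oxy]benzaldehyde | O=Cc1c(O)cc(O[Si](C(C)C)(C(C)C)C(C)C)cc1O | intermediate
3 | 2-hydroxy-6-(methoxymethoxy)-4-[(triisopropylsilyl)oxy]benzaldehyde | O=Cc1c(O)cc(O[Si](C(C)C)(C(C)C)C(C)C)cc1OCOC | intermediate
4 | 2-methylbut-3-en-2-ol | CC(C)(O)C=C | starting material
5 | tert-butyl 2-methylbut-3-en-2-yl carbonate | C=CC(C)(C)OC(=O)OC(C)(C)C | intermediate
6 | 2-(methoxymethoxy)-6-[(2-methylbut-3-en-2-yl)oxy]-4-[(triisopropylsilyl)oxy]benzaldehyde | O=Cc1c(OC(C)(C)C=C)cc(O[Si](C(C)C)(C(C)C)C(C)C)cc1OCOC | intermediate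
7 | 2-hydroxy-6-(methoxymethoxy)-3-(3-methylbut-2-en-1-yl)-4-[(triisopropylsilyl)oxy]benzaldehyde | O=Cc1c(O)c(CC=C(C)C)c(O[Si](C(C)C)(C(C)C)C(C)C)cc1OCOC | intermediate
8 | 2-methoxy-6-(methoxymethoxy)-3-(3-methylbut-2-en-1-yl)-4-[(triisopropylsilyl)oxy]benzaldehyde | O=Cc1c(OC)c(CC=C(C)C)c(O[Si](C(C)C)(C(C)C)C(C)C)cc1OCOC | intermediate
9 | 6-hydroxy-2-methoxy-3-(3-methylbut-2-en-1-yl)-4-[(triisopropylsilyl)oxy]benzaldehyde | O=Cc1c(OC)c(CC=C(C)C)c(O[Si](C(C)C)(C(C)C)C(C)C)cc1O | intermediate
10 | 2-(hydroxymethyl)-3-methoxy-4-(3-methylbut-2-en-1-yl)-5-[(triisopropylsilyl)oxy]phenol | OCc1c(OC)c(CC=C(C)C)c(O[Si](C(C)C)(C(C)C)C(C)C)cc1O | intermediate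
11 | 3-methoxy-4-(3-methylbut-2-en-1-yl)-2-[(4-methylbenzenesulfonyl)methyl]-5-[(triisopropylsilyl)oxy]phenol | COc1c(CC=C(C)C)c(O[Si](C(C)C)(C(C)C)C(C)C)cc(O)c1CS(=O)(=O)c1ccc(C)cc1 | intermediate
12 | 2,4-dihydroxybenzaldehyde | O=Cc1ccc(O)cc1O | starting material
13 | 2-hydroxy-4-[(triisopropylsilyl)oxy]benzaldehyde | O=Cc1ccc(O[Si](C(C)C)(C(C)C)C(C)C)cc1O | intermediate
14 | 3-chloro-3-methylbut-1-yne | C#CC(C)(C)Cl | starting material
15 | 2-[(2-methylbut-3-yn-2-yl)oxy]-4-[(triisopropylsilyl)oxy]benzaldehyde | O=Cc1ccc(O[Si](C(C)C)(C(C)C)C(C)C)cc1OC(C)(C)C#C | intermediate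
16 | 2,2-dimethyl-5-[(triisopropylsilyl)oxy]-2H-chromene-8-carbaldehyde | O=Cc1ccc(O[Si](C(C)C)(C(C)C)C(C)C)c2c1OC(C)(C)C=C2 | intermediate
17 | 8-(2-methoxyethenyl)-2,2-dimethyl-5-[(triisopropylsilyl)oxy]-2H-chromene (E/Z mixture) | COC=Cc1ccc(O[Si](C(C)C)(C(C)C)C(C)C)c2c1OC(C)(C)C=C2 | intermediate
18 | 2-{2,2-dimethyl-5-[(triisopropylsilyl)oxy]-2H-chromen-8-yl}acetaldehyde | O=CCc1ccc(O[Si](C(C)C)(C(C)C)C(C)C)c2c1OC(C)(C)C=C2 | intermediate
19 | 2-{2,2-dimethyl-5-[(triisopropylsilyl)oxy]-2H-chromen-8-yl}acetic acid | OC(=O)Cc1ccc(O[Si](C(C)C)(C(C)C)C(C)C)c2c1OC(C)(C)C=C2 | intermediate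
20 | 2-{2,2-dimethyl-5-[(triisopropylsilyl)oxy]-2H-chromen-8-yl}acetic 2,2-dimethylpropanoic anhydride | CC(C)(C)C(=O)OC(=O)Cc1ccc(O[Si](C(C)C)(C(C)C)C(C)C)c2c1OC(C)(C)C=C2 | intermediate
21 | 5-methoxy-6-methylidene-4-(3-methylbut-2-en-1-yl)-3-[(triisopropylsilyl)oxy]cyclohexa-2,4-dien-1-one | C=C1C(=O)C=C(O[Si](C(C)C)(C(C)C)C(C)C)C(CC=C(C)C)=C1OC | intermediate
22 | (3R)-3-{2,2-dimethyl-5-[(triisopropylsilyl)oxy]-2H-chromen-8-yl}-5-methoxy-6-(3-methylbut-2-en-1-yl)-7-[(triisopropylsilyl)oxy]-3,4-dihydro-2H-chromen-2-one | COc1c(CC=C(C)C)c(O[Si](C(C)C)(C(C)C)C(C)C)cc2c1C[C@H](c1ccc(O[Si](C(C)C)(C(C)C)C(C)C)c3c1OC(C)(C)C=C3)C(=O)O2 | intermediate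
23 | 2-[(2R)-2-{2,2-dimethyl-5-[(triisopropylsilyl)oxy]-2H-chromen-8-yl}-3-hydroxypropyl]-3-methoxy-4-(3-methylbut-2-en-1-yl)-5-[(triisopropylsilyl)oxy]phenol | COc1c(CC=C(C)C)c(O[Si](C(C)C)(C(C)C)C(C)C)cc(O)c1C[C@H](c1ccc(O[Si](C(C)C)(C(C)C)C(C)C)c2c1OC(C)(C)C=C2)CO | intermediate
24 | (3R)-3-{2,2-dimethyl-5-[(triisopropylsilyl)oxy]-2H-chromen-8-yl}-5-methoxy-6-(3-methylbut-2-en-1-yl)-7-[(triisopropylsilyl)oxy]chromane | COc1c(CC=C(C)C)c(O[Si](C(C)C)(C(C)C)C(C)C)cc2c1C[C@H](c1ccc(O[Si](C(C)C)(C(C)C)C(C)C)c3c1OC(C)(C)C=C3)CO2 | intermediate
25 | (3R)-3-(5-hydroxy-2,2-dimethyl-2H-chromen-8-yl)-5-methoxy-6-(3-methylbut-2-en-1-yl)chroman-7-ol | COc1c(CC=C(C)C)c(O)cc2c1C[C@H](c1ccc(O)c3c1OC(C)(C)C=C3)CO2 | target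

## Step count and uncertain steps

Total step count: 18. Longest linear sequence: 11 steps, from 1 through steps 1, 2, 4, 5, 6, 7, 8, 15, 16, 17 and 18. The ring B branch from 12 is 10 steps long.

**Step 15 (key step).**
- What may go wrong:
  - Partial loss of enantiopurity by base-mediated enolisation of the α-aryl lactone. The same danger exists in step 16, at the transient α-aryl aldehyde.
  - Lower facial selectivity than hoped, because the methide carbon is unsubstituted and the transition state is less organised. The sense of induction also rests on a model.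
  - Consumption of 21 by self-condensation, since the phenoxide of 11 is a carbon nucleophile at its free ring position.
  - Acylation of the phenol of 11 by 20 before sulfinate is lost.
- Fallback: auxiliary control instead of catalyst control, setting out from 19 and 11 and returning at 23, so that the lactone 22 is bypassed.
  - Acid 19 is activated as its pivalic mixed anhydride and coupled with lithiated (4R)-4-benzyl-1,3-oxazolidin-2-one to give the imide (4R)-4-benzyl-3-(2-{2,2-dimethyl-5-[(triisopropylsilyl)oxy]-2H-chromen-8-yl}acetyl)-1,3-oxazolidin-2-one F1.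
  - Its chelated (Z)-sodium enolate (NaN(SiMe3)2, THF, −78 °C) is treated with the sodium phenoxide of 11 and warmed to about −40 °C. The released methide should alkylate the enolate on the face away from the benzyl group, as benzylic halides do in the auxiliary-based isoflavan syntheses. This should give the phenol-imide (4R)-4-benzyl-3-[(2R)-2-{2,2-dimethyl-5-[(triisopropylsilyl)oxy]-2H-chromen-8-yl}-3-{6-hydroxy-2-methoxy-3-(3-methylbut-2-en-1-yl)-4-[(triisopropylsilyl)oxy]phenyl}propanoyl]-1,3-oxazolidin-2-one F2.
  - LiBH4 removes the auxiliary reductively and delivers 23.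

**Step 8.**
- What may go wrong:
  - Over-reduction: under the basic borohydride conditions the phenoxide can expel the benzylic oxygen and the resulting methide can take up a second hydride, giving the methyl arene.
  - Oligomerisation: the ionised salicyl alcohol can alkylate the free ring position of another molecule before the sulfinate traps it.
- Fallback: change the order so that no free phenol is present during reduction, setting out from 8 and returning at 11.
  - NaBH4 reduces 8 to [2-methoxy-6-(methoxymethoxy)-3-(3-methylbut-2-en-1-yl)-4-[(triisopropylsilyl)oxy]phenyl]methanol F3.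
  - TolSO2Na in aqueous formic acid converts F3 into 2-methoxy-6-(methoxymethoxy)-3-(3-methylbut-2-en-1-yl)-1-[(4-methylbenzenesulfonyl)methyl]-4-[(triisopropylsilyl)oxy]benzene F4.
  - Aqueous HCl in THF then removes the MOM group to give 11.

**Step 4.**
- What may go wrong:
  - Attack of the phenoxide at the primary end of the allyl cation, or re-ionisation of the tertiary ether and drift to the linear prenyl ether, which would rearrange to the wrong (reverse prenyl) carbon skeleton in step 5.
  - Sluggish reaction of the chelated phenol.
- Fallback: build the tertiary ether from an alkyne, setting out from 3 and returning at 6.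
  - 3 is etherified with 14 under the conditions of step 10 (DBU, CuCl2, MeCN, 0 °C) to give 2-(methoxymethoxy)-6-[(2-methylbut-3-yn-2-yl)oxy]-4-[(triisopropylsilyl)oxy]benzaldehyde F5.
  - Semi-hydrogenation of F5 (H2, Pd on CaCO3 poisoned with Pb(OAc)2, quinoline, EtOAc) gives 6.

**Step 13.**
- What may go wrong:
  - Acid-promoted hydration or dimerisation of the chromene alkene, which is activated by two ortho oxygens.
  - Partial loss of the silyl ether.
  - Aldol self-condensation of the arylacetaldehyde.
- Fallback: a homologation that uses no acid, setting out from 16 and returning at 18, so that steps 12 and 13 are replaced.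
  - Methylenation of 16 (Ph3PCH3Br, NaN(SiMe3)2, THF) gives 8-ethenyl-2,2-dimethyl-5-[(triisopropylsilyl)oxy]-2H-chromene F6.
  - Hydroboration with 9-BBN, which should react at the terminal alkene and not at the hindered ring alkene, followed by NaBO3 oxidation, gives 2-{2,2-dimethyl-5-[(triisopropylsilyl)oxy]-2H-chromen-8-yl}ethan-1-ol F7.
  - Dess–Martin oxidation of F7 gives 18.

## Further compounds

F1 | step 15 | (4R)-4-benzyl-3-(2-{2,2-dimethyl-5-[(triisopropylsilyl)oxy]-2H-chromen-8-yl}acetyl)-1,3-oxazolidin-2-one | O=C1OC[C@@H](Cc2ccccc2)N1C(=O)Cc1ccc(O[Si](C(C)C)(C(C)C)C(C)C)c2c1OC(C)(C)C=C2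
F2 | step 15 | (4R)-4-benzyl-3-[(2R)-2-{2,2-dimethyl-5-[(triisopropylsilyl)oxy]-2H-chromen-8-yl}-3-{6-hydroxy-2-methoxy-3-(3-methylbut-2-en-1-yl)-4-[(triisopropylsilyl)oxy]phenyl}propanoyl]-1,3-oxazolidin-2-one | O=C1OC[C@@H](Cc2ccccc2)N1C(=O)[C@H](Cc1c(O)cc(O[Si](C(C)C)(C(C)C)C(C)C)c(CC=C(C)C)c1OC)c1ccc(O[Si](C(C)C)(C(C)C)C(C)C)c2c1OC(C)(C)C=C2
F3 | step 8 | [2-methoxy-6-(methoxymethoxy)-3-(3-methylbut-2-en-1-yl)-4-[(triisopropylsilyl)oxy]phenyl]methanol | OCc1c(OC)c(CC=C(C)C)c(O[Si](C(C)C)(C(C)C)C(C)C)cc1OCOC
F4 | step 8 | 2-methoxy-6-(methoxymethoxy)-3-(3-methylbut-2-en-1-yl)-1-[(4-methylbenzenesulfonyl)methyl]-4-[(triisopropylsilyl)oxy]benzene | COCOc1cc(O[Si](C(C)C)(C(C)C)C(C)C)c(CC=C(C)C)c(OC)c1CS(=O)(=O)c1ccc(C)cc1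
F5 | step 4 | 2-(methoxymethoxy)-6-[(2-methylbut-3-yn-2-yl)oxy]-4-[(triisopropylsilyl)oxy]benzaldehyde | O=Cc1c(OC(C)(C)C#C)cc(O[Si](C(C)C)(C(C)C)C(C)C)cc1OCOC
F6 | step 13 | 8-ethenyl-2,2-dimethyl-5-[(triisopropylsilyl)oxy]-2H-chromene | C=Cc1ccc(O[Si](C(C)C)(C(C)C)C(C)C)c2c1OC(C)(C)C=C2
F7 | step 13 | 2-{2,2-dimethyl-5-[(triisopropylsilyl)oxy]-2H-chromen-8-yl}ethan-1-ol | OCCc1ccc(O[Si](C(C)C)(C(C)C)C(C)C)c2c1OC(C)(C)C=C2
A1 | alternative 1 | 4-[(2R)-2-{2,2-dimethyl-5-[(triisopropylsilyl)oxy]-2H-chromen-8-yl}-3-[(triisopropylsilyl)oxy]propyl]-3-methoxy-2-(3-methylbut-2-en-1-yl)-5-[(triisopropylsilyl)oxy]phenol | COc1c(CC=C(C)C)c(O)cc(O[Si](C(C)C)(C(C)C)C(C)C)c1C[C@H](c1ccc(O[Si](C(C)C)(C(C)C)C(C)C)c2c1OC(C)(C)C=C2)CO[Si](C(C)C)(C(C)C)C(C)C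
A2 | alternative 1 | 2-[(2R)-2-{2,2-dimethyl-5-[(triisopropylsilyl)oxy]-2H-chromen-8-yl}-3-[(triisopropylsilyl)oxy]propyl]-3-[(triisopropylsilyl)oxy]cyclobut-2-en-1-one | O=C1CC(O[Si](C(C)C)(C(C)C)C(C)C)=C1C[C@H](c1ccc(O[Si](C(C)C)(C(C)C)C(C)C)c2c1OC(C)(C)C=C2)CO[Si](C(C)C)(C(C)C)C(C)C
A3 | alternative 1 | 1-methoxy-5-methylhex-4-en-1-yne | COC#CCC=C(C)C
A4 | alternative 2 | 2-[(3R)-5-methoxy-6-(3-methylbut-2-en-1-yl)-7-[(triisopropylsilyl)oxy]-3,4-dihydro-2H-chromen-3-yl]-5-[(triisopropylsilyl)oxy]phenol | Oc1cc(O[Si](C(C)C)(C(C)C)C(C)C)ccc1[C@@H]1COc2cc(O[Si](C(C)C)(C(C)C)C(C)C)c(CC=C(C)C)c(OC)c2C1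
A5 | alternative 2 | (3E)-1-diazo-4-[(3R)-5-methoxy-6-(3-methylbut-2-en-1-yl)-7-[(triisopropylsilyl)oxy]-3,4-dihydro-2H-chromen-3-yl]but-3-en-2-one | [N-]=[N+]=CC(=O)/C=C/[C@@H]1COc2cc(O[Si](C(C)C)(C(C)C)C(C)C)c(CC=C(C)C)c(OC)c2C1
A6 | alternative 2 | (ethynyloxy)triisopropylsilane | C#CO[Si](C(C)C)(C(C)C)C(C)C
A7 | alternative 3 | (3R)-3-{2,2-dimethyl-5-[(triisopropylsilyl)oxy]-2H-chromen-8-yl}-6-(3-methylbut-2-en-1-yl)-3,4-dihydro-2H-chromene-5,7-diol | Oc1c(CC=C(C)C)c(O)cc2c1C[C@H](c1ccc(O[Si](C(C)C)(C(C)C)C(C)C)c3c1OC(C)(C)C=C3)CO2
A8 | alternative 3 | methyl (3R)-3-{2,2-dimethyl-5-[(triisopropylsilyl)oxy]-2H-chromen-8-yl}-6-(6-methyl-2-oxohept-5-en-1-yl)-3,4-dihydro-2H-pyran-5-carboxylate | COC(=O)C1=C(CC(=O)CCC=C(C)C)OC[C@@H](c2ccc(O[Si](C(C)C)(C(C)C)C(C)C)c3c2OC(C)(C)C=C3)C1
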